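In a one-step world whose rate is proportional to the reagent present, a fixed conversion costs a fixed amount of reagent. So one percent more charge gives more than one percent more left, and the apparent order is one over the fraction of the reagent charge still there.

| flask | left-handed substrate | right-handed substrate | reagent | free catalyst | remark |
|---|---|---|---|---|---|
| green | 0.050 M | 0.050 M | 0.055 M | 7.5 mM | run made earlier |
| flask | 0.050 M | 0.050 M | 0.0550 M | 5.0 mM |  |

green run (percent of the left-handed substrate and right-handed substrate together charged)

| time / min | left-handed product / % | left-handed substrate / % |
|---|---|---|
| 8.00 | 2.1 | 47.3 |
| 20.0 | 5.0 | 44.5 |
| 40.0 | 7.9 | 41.7 |
| 90.0 | 12.6 | 37.2 |

(readings scatter by 0.3 percentage points)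

- free catalyst is single-handed; left-handed substrate and right-handed substrate are mirror images of each other, charged as a racemate, each of them at the stated concentration
- no earlier run changes the charge of free catalyst; that part of a forecast is a guess
- no earlier run changes the charge of reagent; that part of a forecast is a guess

- apparent order in reagent when 20% of the left-handed substrate and right-handed substrate together are converted (percent change of the rate of making left-handed product for one percent more reagent charged)

I can solve two extremes in my head. If the catalyst costs no reagent, reaching 20% leaves a fraction 63.6% of the reagent charge, which gives an order of 1.57. Suppose instead that the whole catalyst charge has died by then, each catalyst taking one reagent in a step also proportional to reagent. Then the catalyst left at a given conversion doesn't depend on the reagent charge, the rate still follows the reagent left, and the fraction falls to 54.5%. I carry the stretch 1.83, one over the fraction of reagent left at the conversion looked at.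

The green run places the flask between these ends. Its rate of making left-handed product falls 2.79-fold from first interval to last, which I read as catalyst dying. This flask starts with less catalyst, 5.0 mM against 7.5 mM, so I commit to the second end. The reagent step in that death is my guess, since no run varies the reagent.

The forecast gives 1.2, lower than my stretch, and it says “True reagent order was never varied”.

The flask gives 1.8, level with the stretch.

    reagent + free catalyst + left-handed substrate → free catalyst + left-handed product (k = 0.270 /M²/s)
    reagent + free catalyst + right-handed substrate → free catalyst + right-handed product (k = 0.150 /M²/s)
    reagent + free catalyst → spent catalyst (k = 0.00440 /M/s)

By 0.800 h the step to left-handed product had 50% of its turnover up to 8.00 h behind it, while free catalyst stood at 54.6% of its charge and spent catalyst at 45.4%. The asked 20% came at 5.04 h, with left-handed product forming at 3.10 × 10⁻⁴ M/h, and at 8.00 h, with free catalyst at 1.40%, reagent stood at 53% of its charge.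

The numbers in the tables are simulated for substances that don't exist; noise was put on by code.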